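**Plan**

1. Numbering (elemane): cyclohexane C-5 to C-10; vinyl C-1=C-2 and methyl C-14 on C-10; isopropenyl C-4(=C-3)–C-15 on C-5; lactone O-6–C-12(=O)–C-11(CH3, OAc)–C-7; acyloxy group on C-8.
2. Cuts, in retrosynthetic order: C-1=C-2 (Wittig); lactone O-6–C-12 (translactonisation out of a C-1 acetal); O-8–acyl with inversion (Mitsunobu); then the ring bonds C-8–C-9 and C-5–C-10 together; then C-7–C-11 and C-6–C-7 (two aldol unions) and O-6–C-1 (acetal exchange).
3. Enabling feature: on the cyclohexane chair O-6 (on C-6) and C-1 (on C-10) are 1,3-syn-diaxial, and C-9/C-10/C-14/C-1 is a methacrolein unit. O-6 therefore carries that unit as a mixed acetal, which protects O-6, later becomes the vinyl group, and makes the quaternary centre C-10 a bridgehead.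
4. Forward: the acyclic chain C-8–C-7–C-6–C-5=C-4 with the C-11 unit is built first. An acyl radical at C-8 then closes a seven-membered acetal ring at C-9, and the C-10 radical closes across that ring onto C-5, so the cyclohexane appears inside a 6-oxabicyclo[3.2.1]octane. The γ-lactone closes when O-6 is released from the acetal.
5. Stereochemistry: C-6 from a chiral diamine/Sn(OTf)2 Mukaiyama aldol; C-11 and C-7 from a bis(oxazoline)/Cu(OTf)2 pyruvate aldol (syn, matched with C-6); C-10 from the tether; C-5 from allylic strain in the transannular closure; C-8 from exo hydride attack followed by SN2 inversion.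

Key step: step 8

Remark: the facial senses of the two catalytic aldol steps are assigned by analogy with the parent reactions of these catalysts; if either proves opposite, the antipodal ligand is used. The acetal carbon C-1 is carried as both epimers from 7 to 18 and is no longer stereogenic in 19 and 20.

**Route**

Step 1
Reactants: 1 S-ethyl ethanethioate
Product: 2 1-(ethylsulfanyl)-1-[(trimethylsilyl)oxy]ethene
Conditions: LiN(i-Pr)2, THF, −78 °C; Me3SiCl, −78 to 0 °C
Reagents that add atoms: chlorotrimethylsilane, C[Si](C)(C)Cl
Why: Kinetic deprotonation of the thioester and O-silylation of the lithium enolate (silyl ketene acetal formation) should give the nucleophile for the Mukaiyama aldol, and no stereocenter is formed.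

Step 2
Reactants: 2 1-(ethylsulfanyl)-1-[(trimethylsilyl)oxy]ethene; 3 3-methylbut-2-enal
Product: 5 S-ethyl (3S)-3-hydroxy-5-methylhex-4-enethioate, via trimethylsilyl ether 4 (not isolated)
Conditions: Sn(OTf)2 (20 mol %), (S)-1-methyl-2-(piperidin-1-ylmethyl)pyrrolidine (22 mol %), EtCN, −78 °C, slow addition of 2 and 3; then citric acid, THF–H2O, 0 °C
Reagents that add atoms: none
Why: Mukaiyama aldol addition under the chiral diamine complex of divalent tin triflate, in which the aldehyde held in the chiral pocket should be attacked on one face to set C-6 as (S), after which the silyl ether formed by silyl transfer is cleaved in the work-up.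

Step 3
Reactants: 5 S-ethyl (3S)-3-hydroxy-5-methylhex-4-enethioate; 6 3,3-dimethoxy-2-methylprop-1-ene (methacrolein dimethyl acetal)
Product: 7 S-ethyl (3S)-3-[(1-methoxy-2-methylprop-2-en-1-yl)oxy]-5-methylhex-4-enethioate (both epimers at the acetal carbon)
Conditions: 6 (5 equiv), pyridinium p-toluenesulfonate (5 mol %), 5 Å molecular sieves, CH2Cl2, 0 to 23 °C
Reagents that add atoms: none
Why: Acid-catalysed transacetalisation with excess 6 and removal of methanol should exchange one methoxy group for the secondary alcohol without touching C-6, which installs the methacrolein unit (C-9, C-10, C-14, C-1) on O-6 as tether and protecting group in one.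

Step 4
Reactants: 7 S-ethyl (3S)-3-[(1-methoxy-2-methylprop-2-en-1-yl)oxy]-5-methylhex-4-enethioate
Product: 8 (3R)-1-(ethylsulfanyl)-3-[(1-methoxy-2-methylprop-2-en-1-yl)oxy]-5-methyl-1-[(trimethylsilyl)oxy]hexa-1,4-diene (silyl ketene acetal of 7; C-6 unchanged in space; mixture of geometric isomers at C-7=C-8, mainly Z)
Conditions: LiN(i-Pr)2, Me3SiCl (in situ quench), THF, −78 °C
Reagents that add atoms: chlorotrimethylsilane, C[Si](C)(C)Cl
Why: Enolisation of the thioester with immediate O-silylation (silyl ketene acetal formation) at −78 °C, where β-elimination of the acetal oxygen should not compete, and the double-bond geometry is not critical because the next step is stereoconvergent.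

Step 5
Reactants: 8 silyl ketene acetal of 7; 9 methyl 2-oxopropanoate (methyl pyruvate)
Product: 11 methyl (2S,3S,4R)-3-[(ethylsulfanyl)carbonyl]-2-hydroxy-4-[(1-methoxy-2-methylprop-2-en-1-yl)oxy]-2,6-dimethylhept-5-enoate, via trimethylsilyl ether 10 (not isolated)
Conditions: Cu(OTf)2 (10 mol %), 2,2'-(propane-2,2-diyl)bis[(4S)-4-tert-butyl-4,5-dihydro-1,3-oxazole] (11 mol %), THF, −78 °C; then Bu4NF, AcOH, THF, 0 °C
Reagents that add atoms: none
Why: Catalytic enantioselective Mukaiyama aldol addition to the pyruvate chelated on the divalent copper bis(oxazoline) complex, which should expose one ketone face (C-11 S) and give the 7,11-syn adduct through the open transition state, while attack on the enol silane anti to the C-6 oxygen (substrate bias) leads to the same C-7 configuration, so the pairing is matched.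

Step 6
Reactants: 11 methyl (2S,3S,4R)-3-[(ethylsulfanyl)carbonyl]-2-hydroxy-4-[(1-methoxy-2-methylprop-2-en-1-yl)oxy]-2,6-dimethylhept-5-enoate
Product: 12 methyl (2S,3S,4R)-2-(acetyloxy)-3-[(ethylsulfanyl)carbonyl]-4-[(1-methoxy-2-methylprop-2-en-1-yl)oxy]-2,6-dimethylhept-5-enoate
Conditions: Ac2O, 4-(dimethylamino)pyridine, Et3N, CH2Cl2, 35 °C
Reagents that add atoms: acetic anhydride, CC(=O)OC(C)=O
Why: Nucleophile-catalysed acetylation of the tertiary alcohol installs the C-11 acetate of the target early and blocks retro-aldol cleavage of the C-7–C-11 bond in later steps.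

Step 7
Reactants: 12 methyl (2S,3S,4R)-2-(acetyloxy)-3-[(ethylsulfanyl)carbonyl]-4-[(1-methoxy-2-methylprop-2-en-1-yl)oxy]-2,6-dimethylhept-5-enoate
Product: 13 methyl (2S,3S,4R)-2-(acetyloxy)-3-formyl-4-[(1-methoxy-2-methylprop-2-en-1-yl)oxy]-2,6-dimethylhept-5-enoate
Conditions: Et3SiH, Pd/C (10 wt %), acetone, 23 °C
Reagents that add atoms: none
Why: Fukuyama reduction (palladium-catalysed hydrosilane reduction of a thioester) should give the C-8 aldehyde without touching the methyl ester, the acetate or the acetal.

Step 8
Reactants: 13 methyl (2S,3S,4R)-2-(acetyloxy)-3-formyl-4-[(1-methoxy-2-methylprop-2-en-1-yl)oxy]-2,6-dimethylhept-5-enoate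
Product: 14 methyl (2S)-2-(acetyloxy)-2-[7-methoxy-1-methyl-3-oxo-8-(prop-1-en-2-yl)-6-oxabicyclo[3.2.1]octan-4-yl]propanoate (ring carbons arranged as C-5, C-6, C-7 and C-10 of 20; isopropenyl on the side of the O–C bridge)
Conditions: (Bu4N)4[W10O32] (3 mol %), Co(dmgH)2(py)Cl (5 mol %), MeCN (0.01 M), 390 nm LEDs, 10 °C, Ar
Reagents that add atoms: none
Why: Proposed new method: excited decatungstate should abstract the formyl hydrogen of 13 (the most hydridic and most exposed C–H) to give the C-8 acyl radical, which adds 7-endo-trig to the unsubstituted terminus C-9 of the tethered 1,1-disubstituted alkene; the tertiary C-10 radical then lies inside the seven-membered acetal ring and closes 5-exo-trig across it onto C-5 of the trisubstituted alkene, and the tertiary C-4 radical is dehydrogenated at a methyl group by the cobaloxime, which releases the isopropenyl group and H2, so that one operation forms C-8–C-9 and C-5–C-10. The closest known reaction types are decatungstate-mediated hydroacylation through acyl radicals, 7-endo acyl-radical cyclisation onto 2-substituted alkenes, and decatungstate/cobaloxime acceptorless desaturation; joining them in an annulating cascade is the new element. The first closure makes the oxepanone ring (7-endo), the second makes the five-membered acetal ring and with it the cyclohexanone (5-exo, transannular), giving the 6-oxabicyclo[3.2.1]octane. C-10 becomes a bridgehead, so the O-6–C-1 tether fixes it relative to C-6 (C-1 cis to O-6, methyl equatorial on the carbocycle); at C-5 the alkene should react in the rotamer in which C-4 avoids eclipsing the C-6–C-7 bond, which puts the isopropenyl group over the acetal bridge, that is equatorial and cis to O-6; C-7 is untouched and stays equatorial next to the new ketone. The step needs 7-endo closure to outrun decarbonylation and 6-exo attack (helped by the substituent on C-10, the low temperature and the dilution) and needs site-selective hydrogen abstraction (helped by the polarity and exposure of the formyl C–H).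

Step 9
Reactants: 14 methyl (2S)-2-(acetyloxy)-2-[7-methoxy-1-methyl-3-oxo-8-(prop-1-en-2-yl)-6-oxabicyclo[3.2.1]octan-4-yl]propanoate
Product: 15 methyl (2S)-2-(acetyloxy)-2-[3-hydroxy-7-methoxy-1-methyl-8-(prop-1-en-2-yl)-6-oxabicyclo[3.2.1]octan-4-yl]propanoate (C-8 hydroxyl on the face of the O–C bridge, the C-8 epimer of the target arrangement)
Conditions: LiBH(s-Bu)3, THF, −78 °C; AcOH quench at −78 °C; used without delay
Reagents that add atoms: none
Why: The bulky hydride should attack the ketone of the bicyclo[3.2.1]octan-3-one from the face of the one-carbon bridge, as bulky hydrides do with related bicyclic ketones, which places the C-8 hydroxyl on the face of the acetal bridge.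

Step 10
Reactants: 15 endo alcohol from step 9; 16 3-methylbut-3-enoic acid
Product: 17 methyl (2S)-2-(acetyloxy)-2-{7-methoxy-1-methyl-3-[(3-methylbut-3-enoyl)oxy]-8-(prop-1-en-2-yl)-6-oxabicyclo[3.2.1]octan-4-yl}propanoate (acyloxy group on the face of the one-carbon bridge, C-8 as in 20)
Conditions: PPh3, diisopropyl azodicarboxylate, toluene, 0 to 23 °C
Reagents that add atoms: none
Why: Mitsunobu esterification should displace the activated C-8 oxygen with inversion, the carboxylate entering from the open face of the one-carbon bridge, which sets the target configuration at C-8 and introduces the β,γ-unsaturated ester under neutral conditions that do not move its double bond.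

Step 11
Reactants: 17 bicyclic acetal ester from step 10
Product: 19 (3S,3aS,4R,6R,7R,7aR)-3-(acetyloxy)-6-formyl-3,6-dimethyl-2-oxo-7-(prop-1-en-2-yl)octahydro-1-benzofuran-4-yl 3-methylbut-3-enoate, via lactol 18 (not isolated)
Conditions: AcOH–THF–H2O (3:1:1), 40 °C; then pyridinium p-toluenesulfonate (0.2 equiv), toluene, 70 °C, 4 Å molecular sieves
Reagents that add atoms: water, O
Why: Mild acid hydrolysis of the bridging methyl acetal should give the lactol, and under weak acid catalysis with removal of methanol the axial O-6 hydroxyl lactonises onto the C-12 methyl ester (five-membered, cis-fused), which releases C-1 as the free aldehyde without touching any stereocenter.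

Step 12
Reactants: 19 aldehyde lactone from step 11
Product: 20 (3S,3aS,4R,6S,7R,7aR)-3-(acetyloxy)-6-ethenyl-3,6-dimethyl-2-oxo-7-(prop-1-en-2-yl)octahydro-1-benzofuran-4-yl 3-methylbut-3-enoate (CNP0106639.1)
Conditions: Ph3PCH3Br, KN(SiMe3)2, THF, −78 °C; then 19 (ylide 1.1 equiv), −78 to −20 °C
Reagents that add atoms: methyltriphenylphosphonium bromide, C[P+](c1ccccc1)(c1ccccc1)c1ccccc1.[Br-]
Why: Wittig methylenation of the non-enolisable neopentyl aldehyde at low temperature should give the vinyl group, the ylide being too weak a base to deprotonate the β,γ-unsaturated ester and the esters being inert at this temperature.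

**Compound list**

1 | S-ethyl ethanethioate | CCSC(C)=O | starting material
2 | 1-(ethylsulfanyl)-1-[(trimethylsilyl)oxy]ethene | C=C(O[Si](C)(C)C)SCC | intermediate
3 | 3-methylbut-2-enal | CC(C)=CC=O | starting material
4 | S-ethyl (3S)-5-methyl-3-[(trimethylsilyl)oxy]hex-4-enethioate (not isolated) | CCSC(=O)C[C@H](O[Si](C)(C)C)C=C(C)C | intermediate
5 | S-ethyl (3S)-3-hydroxy-5-methylhex-4-enethioate | CCSC(=O)C[C@H](O)C=C(C)C | intermediate
6 | 3,3-dimethoxy-2-methylprop-1-ene | COC(OC)C(C)=C | starting material
7 | S-ethyl (3S)-3-[(1-methoxy-2-methylprop-2-en-1-yl)oxy]-5-methylhex-4-enethioate (both acetal epimers) | CCSC(=O)C[C@H](OC(OC)C(C)=C)C=C(C)C | intermediate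
8 | (3R)-1-(ethylsulfanyl)-3-[(1-methoxy-2-methylprop-2-en-1-yl)oxy]-5-methyl-1-[(trimethylsilyl)oxy]hexa-1,4-diene (mixture of geometric isomers) | CCSC(O[Si](C)(C)C)=C[C@H](OC(OC)C(C)=C)C=C(C)C | intermediate
9 | methyl 2-oxopropanoate | CC(=O)C(=O)OC | starting material
10 | methyl (2S,3S,4R)-3-[(ethylsulfanyl)carbonyl]-4-[(1-methoxy-2-methylprop-2-en-1-yl)oxy]-2,6-dimethyl-2-[(trimethylsilyl)oxy]hept-5-enoate (not isolated) | CCSC(=O)[C@H]([C@](C)(O[Si](C)(C)C)C(=O)OC)[C@H](OC(OC)C(C)=C)C=C(C)C | intermediate
11 | methyl (2S,3S,4R)-3-[(ethylsulfanyl)carbonyl]-2-hydroxy-4-[(1-methoxy-2-methylprop-2-en-1-yl)oxy]-2,6-dimethylhept-5-enoate | CCSC(=O)[C@H]([C@](C)(O)C(=O)OC)[C@H](OC(OC)C(C)=C)C=C(C)C | intermediate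
12 | methyl (2S,3S,4R)-2-(acetyloxy)-3-[(ethylsulfanyl)carbonyl]-4-[(1-methoxy-2-methylprop-2-en-1-yl)oxy]-2,6-dimethylhept-5-enoate | CCSC(=O)[C@H]([C@](C)(OC(C)=O)C(=O)OC)[C@H](OC(OC)C(C)=C)C=C(C)C | intermediate
13 | methyl (2S,3S,4R)-2-(acetyloxy)-3-formyl-4-[(1-methoxy-2-methylprop-2-en-1-yl)oxy]-2,6-dimethylhept-5-enoate | O=C[C@H]([C@](C)(OC(C)=O)C(=O)OC)[C@H](OC(OC)C(C)=C)C=C(C)C | intermediate
14 | methyl (2S)-2-(acetyloxy)-2-[7-methoxy-1-methyl-3-oxo-8-(prop-1-en-2-yl)-6-oxabicyclo[3.2.1]octan-4-yl]propanoate | COC1O[C@@H]2[C@H](C(C)=C)[C@@]1(C)CC(=O)[C@@H]2[C@](C)(OC(C)=O)C(=O)OC | intermediate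
15 | methyl (2S)-2-(acetyloxy)-2-[3-hydroxy-7-methoxy-1-methyl-8-(prop-1-en-2-yl)-6-oxabicyclo[3.2.1]octan-4-yl]propanoate (hydroxyl on the face of the O–C bridge) | COC1O[C@@H]2[C@H](C(C)=C)[C@@]1(C)C[C@H](O)[C@@H]2[C@](C)(OC(C)=O)C(=O)OC | intermediate
16 | 3-methylbut-3-enoic acid | CC(=C)CC(=O)O | starting material
17 | methyl (2S)-2-(acetyloxy)-2-{7-methoxy-1-methyl-3-[(3-methylbut-3-enoyl)oxy]-8-(prop-1-en-2-yl)-6-oxabicyclo[3.2.1]octan-4-yl}propanoate (acyloxy on the face of the one-carbon bridge) | COC1O[C@@H]2[C@H](C(C)=C)[C@@]1(C)C[C@@H](OC(=O)CC(C)=C)[C@@H]2[C@](C)(OC(C)=O)C(=O)OC | intermediate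
18 | 7-hydroxy analogue of 17 (lactol, not isolated) | OC1O[C@@H]2[C@H](C(C)=C)[C@@]1(C)C[C@@H](OC(=O)CC(C)=C)[C@@H]2[C@](C)(OC(C)=O)C(=O)OC | intermediate
19 | (3S,3aS,4R,6R,7R,7aR)-3-(acetyloxy)-6-formyl-3,6-dimethyl-2-oxo-7-(prop-1-en-2-yl)octahydro-1-benzofuran-4-yl 3-methylbut-3-enoate | O=C[C@]1(C)C[C@@H](OC(=O)CC(=C)C)[C@H]2[C@H](OC(=O)[C@@]2(C)OC(C)=O)[C@@H]1C(=C)C | intermediate
20 | (3S,3aS,4R,6S,7R,7aR)-3-(acetyloxy)-6-ethenyl-3,6-dimethyl-2-oxo-7-(prop-1-en-2-yl)octahydro-1-benzofuran-4-yl 3-methylbut-3-enoate | C=C[C@]1(C)C[C@@H](OC(=O)CC(=C)C)[C@H]2[C@H](OC(=O)[C@@]2(C)OC(C)=O)[C@@H]1C(=C)C | target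

**Count and risks**

Total step count: 12. Longest linear sequence: 12 steps (1 to 20).

Step 8 (carries the label). What may go wrong: loss of CO from the acyl radical before the slow 7-endo closure; hydrogen abstraction at the acetal or allylic C–H bonds instead of the formyl C–H; cobalt hydride isomerisation of the 1,1-disubstituted alkene; desaturation toward the ring carbon instead of a methyl group. The fallback uses a known radical chain without photocatalyst; it sets out from aldehyde 13 and comes back at ketone 14. Pinnick oxidation (NaClO2, NaH2PO4, 2-methylbut-2-ene, t-BuOH–H2O) should give the carboxylic acid F1. Its acid chloride, made under neutral conditions with 1-chloro-N,N,2-trimethylprop-1-en-1-amine in CH2Cl2, is treated with KSC(=S)OEt to give the S-acyl O-ethyl xanthate F2. Visible light (or dilauroyl peroxide in refluxing 1,2-dichloroethane) at high dilution starts a degenerative xanthate-transfer chain: the same acyl radical closes 7-endo and then 5-exo, and the tertiary C-4 radical takes the xanthate group from F2 to give the tertiary xanthate F3. The reversible xanthate transfer gives the acyl radical the lifetime that the slow first closure needs. Thermolysis of F3 (Chugaev-type syn-elimination, diphenyl ether, 150 °C) should give 14.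

Step 5. What may go wrong: slow addition of the β-branched, hindered enol silane; ionisation of the mixed acetal by the silyl triflate that carries the catalytic turnover; or facial control by C-6 that opposes the catalyst. The fallback replaces the catalyst-controlled silyl ketene acetal addition by a chelation-controlled metal enolate aldol; it sets out from thioester 7 and comes back at 11. The lithium enolate (LiN(SiMe3)2, THF, −78 °C) is transmetalated with ClTi(Oi-Pr)3 and treated with methyl pyruvate at −78 °C, so that C-7 is set anti to the C-6 oxygen by the substrate and the two oxygens are held syn in a closed chelated transition state; the C-11 epimers would be separated. This passes through no new isolated compound (F0).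

Step 10. What may go wrong: elimination across C-8/C-9 or C-7/C-8 in place of substitution, or failure to activate the hindered hydroxyl that sits on the face of the acetal bridge. The fallback separates activation from displacement; it sets out from alcohol 15 and comes back at ester 17. Mesylation (MsCl, Et3N, CH2Cl2, −20 °C) gives the methanesulfonate F4, which is displaced with inversion by caesium 3-methylbut-3-enoate (from 16 and Cs2CO3) with 18-crown-6 in DMF at 50 °C, a carboxylate displacement that tends to favour substitution over elimination.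

**Further compounds**

F1 | step 8 | carboxylic acid from 13 (C-8 formyl oxidised to carboxyl, otherwise unchanged) | OC(=O)[C@H]([C@](C)(OC(C)=O)C(=O)OC)[C@H](OC(OC)C(C)=C)C=C(C)C
F2 | step 8 | S-acyl O-ethyl xanthate of F1 (C-8(=O)–S–C(=S)OEt) | CCOC(=S)SC(=O)[C@H]([C@](C)(OC(C)=O)C(=O)OC)[C@H](OC(OC)C(C)=C)C=C(C)C
F3 | step 8 | tertiary xanthate: 14 with a 2-[(ethoxycarbonothioyl)sulfanyl]propan-2-yl group on C-5 in place of isopropenyl | COC1O[C@@H]2[C@H](C(C)(C)SC(=S)OCC)[C@@]1(C)CC(=O)[C@@H]2[C@](C)(OC(C)=O)C(=O)OC
F0 | step 5 | none | none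
F4 | step 10 | methanesulfonate of 15 | COC1O[C@@H]2[C@H](C(C)=C)[C@@]1(C)C[C@H](OS(C)(=O)=O)[C@@H]2[C@](C)(OC(C)=O)C(=O)OC
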